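**Retrosynthetic overview**
- The target is opened at the O-1 to C-2 bond to a 2'-hydroxychalcone; ring C is closed last by a catalytic enantioselective oxa-Michael addition (a chalcone-isomerase mimic) that sets C-2.
- The chalcone is cut at the enone C=C (Claisen–Schmidt) into a 3,5-diprenylated 2,4-dihydroxyacetophenone and 2,2-dimethyl-2H-chromene-6-carbaldehyde, with no protecting groups.
- The chromene pyran ring comes from an ortho-prenylphenol by dehydrogenation to an ortho-quinone methide and oxa-6π electrocyclisation, as in the plant pathway.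
- Both prenylated arenes come from direct C-prenylation of 2,4-dihydroxyacetophenone and 4-hydroxybenzaldehyde with prenyl bromide.
- Ring order: rings A and B are bought; the chromene pyran ring is formed first (step 3) and ring C last (step 5).

The pseudo-enantiomer of the thiourea (quinine- or quinidine-derived) giving the (2S) configuration that the target SMILES requires is fixed in a first analytical run (chiral HPLC, CD).

**Step 1**
Reactants: 1 2,4-dihydroxyacetophenone; 2 prenyl bromide (1-bromo-3-methylbut-2-ene)
Product: 5 diprenylresacetophenone (1-[2,4-dihydroxy-3,5-bis(3-methylbut-2-en-1-yl)phenyl]ethan-1-one), via 3-prenyl monoadduct 3 (not isolated), via 5-prenyl monoadduct 4 (not isolated)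
Conditions: 2 (2.5 equiv), 10% aq KOH, 0 °C to rt, 24 h; dil. HCl; chromatography
Reagents that add atoms: prenyl bromide 2, CC(C)=CCBr
Why: Phenoxide C-alkylation in water, where the solvated oxygen is shielded and the soft allylic bromide attacks the two ring carbons ortho to the 4-oxygen one after the other (through 3 or 4), giving 5 in one step in modest yield beside separable mono- and O-alkylated material; no stereocentre is formed.

**Step 2**
Reactants: 6 4-hydroxybenzaldehyde; 2 prenyl bromide
Product: 7 ortho-prenylphenol aldehyde (4-hydroxy-3-(3-methylbut-2-en-1-yl)benzaldehyde)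
Conditions: 2 (1.1 equiv), 10% aq KOH, rt, 24–48 h; dil. HCl; chromatography
Reagents that add atoms: prenyl bromide 2, CC(C)=CCBr
Why: The same aqueous phenoxide ortho-C-prenylation, here stopped at mono-alkylation by stoichiometry (modest yield, with O-prenyl ether and dialkylated by-products removed by chromatography); no stereocentre is formed.

**Step 3**
Reactants: 7 ortho-prenylphenol aldehyde
Product: 9 chromene aldehyde (2,2-dimethyl-2H-chromene-6-carbaldehyde), via ortho-quinone methide 8 (not isolated)
Conditions: DDQ (1.1 equiv), 1,4-dioxane, 90 °C, 2 h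
Reagents that add atoms: none
Why: DDQ dehydrogenation removes hydride from the benzylic CH2 ortho to the phenol to give ortho-quinone methide 8, which closes by oxa-6π electrocyclisation to the 2,2-dimethylchromene, the laboratory counterpart of the oxidative cyclisation of ortho-prenylphenols in plants; the aldehyde is untouched and no stereocentre is formed.

**Step 4**
Reactants: 5 diprenylresacetophenone; 9 chromene aldehyde
Product: 11 chalcone ((2E)-1-[2,4-dihydroxy-3,5-bis(3-methylbut-2-en-1-yl)phenyl]-3-(2,2-dimethyl-2H-chromen-6-yl)prop-2-en-1-one), via aldol adduct 10 (not isolated)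
Conditions: 9 (1.1 equiv), 50% aq KOH (excess), EtOH, N2, rt, 48–72 h; cold 1 M HCl to pH 5; chromatography to remove any racemic flavanone
Reagents that add atoms: none
Why: Claisen–Schmidt condensation between the only enolisable ketone and a non-enolisable aldehyde, in which aldol 10 dehydrates by E1cB to the thermodynamic E-enone and the strong base keeps the product as the open chalcone phenolate so that ring C does not close prematurely; the carbinol centre of 10 is lost on dehydration.

**Step 5**
Reactants: 11 chalcone
Product: 12 target flavanone ((2S)-2-(2,2-dimethyl-2H-chromen-6-yl)-7-hydroxy-6,8-bis(3-methylbut-2-en-1-yl)-2,3-dihydro-4H-chromen-4-one)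
Conditions: 9-amino-9-deoxy-epi-quinine- or 9-amino-9-deoxy-epi-quinidine-derived N-[3,5-bis(trifluoromethyl)phenyl]thiourea (20 mol%, the pseudo-enantiomer that gives 2S), PhMe (0.05 M), 4 Å MS, 0 °C to rt; stop at peak ee (chiral HPLC); SiO2 plug; recrystallise
Reagents that add atoms: none
Why: Proposed new method: a chalcone-isomerase-like 6-endo-trig intramolecular oxa-Michael addition in which the quinuclidine nitrogen acts as general base on the 2'-OH while the thiourea hydrogen-bonds the enone carbonyl and presents one enantioface of the β-carbon to the phenol oxygen, so that C-2 is set as S under kinetic control; the closest known chemistry is the cinchona-alkaloid- and cinchona-thiourea-catalysed asymmetric cyclisation of 2'-hydroxychalcones and of their α-alkoxycarbonyl-activated analogues to flavanones, extended here to an unactivated chalcone carrying a free 4'-OH that is shielded by two ortho prenyl groups, with retro-Michael erosion limited by the non-polar solvent, low temperature and the lack of a free para-hydroxyl on ring B.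

**Compound list**
1 | 2,4-dihydroxyacetophenone (1-(2,4-dihydroxyphenyl)ethan-1-one) | CC(=O)c1ccc(O)cc1O | starting material
2 | prenyl bromide (1-bromo-3-methylbut-2-ene) | CC(C)=CCBr | starting material
3 | 3-prenyl monoadduct (1-[2,4-dihydroxy-3-(3-methylbut-2-en-1-yl)phenyl]ethan-1-one) | CC(=O)c1ccc(O)c(CC=C(C)C)c1O | intermediate
4 | 5-prenyl monoadduct (1-[2,4-dihydroxy-5-(3-methylbut-2-en-1-yl)phenyl]ethan-1-one) | CC(=O)c1cc(CC=C(C)C)c(O)cc1O | intermediate
5 | diprenylresacetophenone (1-[2,4-dihydroxy-3,5-bis(3-methylbut-2-en-1-yl)phenyl]ethan-1-one) | CC(=O)c1cc(CC=C(C)C)c(O)c(CC=C(C)C)c1O | intermediate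
6 | 4-hydroxybenzaldehyde | O=Cc1ccc(O)cc1 | starting material
7 | ortho-prenylphenol aldehyde (4-hydroxy-3-(3-methylbut-2-en-1-yl)benzaldehyde) | CC(C)=CCc1cc(C=O)ccc1O | intermediate
8 | ortho-quinone methide ((3Z)-3-(3-methylbut-2-en-1-ylidene)-4-oxocyclohexa-1,5-diene-1-carbaldehyde) | CC(C)=C/C=C1\C(=O)C=CC(C=O)=C1 | intermediate
9 | chromene aldehyde (2,2-dimethyl-2H-chromene-6-carbaldehyde) | CC1(C)C=Cc2cc(C=O)ccc2O1 | intermediate
10 | aldol adduct, racemic (1-[2,4-dihydroxy-3,5-bis(3-methylbut-2-en-1-yl)phenyl]-3-(2,2-dimethyl-2H-chromen-6-yl)-3-hydroxypropan-1-one) | CC(C)=CCc1cc(C(=O)CC(O)c2ccc3c(c2)C=CC(C)(C)O3)c(O)c(CC=C(C)C)c1O | intermediate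
11 | chalcone ((2E)-1-[2,4-dihydroxy-3,5-bis(3-methylbut-2-en-1-yl)phenyl]-3-(2,2-dimethyl-2H-chromen-6-yl)prop-2-en-1-one) | CC(C)=CCc1cc(C(=O)/C=C/c2ccc3c(c2)C=CC(C)(C)O3)c(O)c(CC=C(C)C)c1O | intermediate
12 | target flavanone ((2S)-2-(2,2-dimethyl-2H-chromen-6-yl)-7-hydroxy-6,8-bis(3-methylbut-2-en-1-yl)-2,3-dihydro-4H-chromen-4-one) | CC(C)=CCc1cc2c(c(CC=C(C)C)c1O)O[C@H](c1ccc3c(c1)C=CC(C)(C)O3)CC2=O | target

**Step count and risks**
Total steps: 5. Longest linear sequence: 4 (6 → 7 → 9 → 11 → 12); the other branch is 1 → 5, joining at step 4.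

The three steps most likely to fail:

Step 5 (enantioselective oxa-Michael). The risks are low ee, slow turnover because the acidic 7-OH ties up the amine, and erosion by the reverse reaction. The fallback sets out from 11 and comes back at 12. Chalcone 11 is cyclised without stereocontrol (NaOAc, EtOH, reflux) to the racemic flavanone F1. F1 is then resolved kinetically by asymmetric transfer hydrogenation (RuCl[(R,R)-TsDPEN](p-cymene) 1 mol%, HCO2H/Et3N 5:2, EtOAc, rt, to about 50–55% conversion). This catalyst forms 4R alcohols, which is the matched case for the 2R ketone (hydride enters anti to the 2-aryl group). The 2R enantiomer is therefore removed as the cis-(2R,4R)-flavan-4-ol F2, and the unreacted 2S ketone is 12, separated by chromatography.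

Step 1 (double C-prenylation). The risk is a mixture of mono-, di-, O- and gem-alkylated products with a low yield of 5. The fallback sets out from 1 and comes back at 5. Both positions ortho to the 4-OH are iodinated (I2, HIO3, EtOH/H2O, rt) to 1-(2,4-dihydroxy-3,5-diiodophenyl)ethan-1-one F3. A double Stille coupling with tributyl(3-methylbut-2-en-1-yl)stannane (Pd(PPh3)4, zerovalent palladium, DMF, 90 °C) then gives 5. The halogens fix the regiochemistry and the linear prenyl group is transferred.

Step 4 (Claisen–Schmidt on the unprotected ketone). The risk is sluggish enolisation of the dianion formed from the acidic 4-OH. The fallback sets out from 5 and comes back at 11. The 4-OH is masked as its methoxymethyl ether (MOMCl, K2CO3, acetone, rt; the chelated 2-OH does not react) to give 1-[2-hydroxy-4-(methoxymethoxy)-3,5-bis(3-methylbut-2-en-1-yl)phenyl]ethan-1-one F4. F4 is condensed with 9 (KOH, EtOH, rt) to (2E)-1-[2-hydroxy-4-(methoxymethoxy)-3,5-bis(3-methylbut-2-en-1-yl)phenyl]-3-(2,2-dimethyl-2H-chromen-6-yl)prop-2-en-1-one F5. Brief treatment of F5 with HCl in MeOH at rt removes the acetal and gives 11.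

**Further compounds**
F1 | step 5 | racemic flavanone (2-(2,2-dimethyl-2H-chromen-6-yl)-7-hydroxy-6,8-bis(3-methylbut-2-en-1-yl)-2,3-dihydro-4H-chromen-4-one) | CC(C)=CCc1cc2c(c(CC=C(C)C)c1O)OC(c1ccc3c(c1)C=CC(C)(C)O3)CC2=O
F2 | step 5 | cis-(2R,4R)-flavan-4-ol ((2R,4R)-2-(2,2-dimethyl-2H-chromen-6-yl)-6,8-bis(3-methylbut-2-en-1-yl)-3,4-dihydro-2H-chromene-4,7-diol) | CC(C)=CCc1cc2c(c(CC=C(C)C)c1O)O[C@@H](c1ccc3c(c1)C=CC(C)(C)O3)C[C@H]2O
F3 | step 1 | 1-(2,4-dihydroxy-3,5-diiodophenyl)ethan-1-one | CC(=O)c1cc(I)c(O)c(I)c1O
F4 | step 4 | 1-[2-hydroxy-4-(methoxymethoxy)-3,5-bis(3-methylbut-2-en-1-yl)phenyl]ethan-1-one | CC(=O)c1cc(CC=C(C)C)c(OCOC)c(CC=C(C)C)c1O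
F5 | step 4 | (2E)-1-[2-hydroxy-4-(methoxymethoxy)-3,5-bis(3-methylbut-2-en-1-yl)phenyl]-3-(2,2-dimethyl-2H-chromen-6-yl)prop-2-en-1-one | CC(C)=CCc1cc(C(=O)/C=C/c2ccc3c(c2)C=CC(C)(C)O3)c(O)c(CC=C(C)C)c1OCOC
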